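## Structural features

The target is a 2-arylbenzofuran: a benzene ring A fused to a furan, with a 2,4-dihydroxyphenyl ring B on C2 and a formyl group on C3. Ring A is a fully differentiated phloroglucinol, with a free OH on C4, a 3-hydroxy-3-methylbutyl chain on C5, OMe on C6, H on C7 and the furan oxygen on C7a. The target has no stereocentre, so no two stereocentres stand next to each other and nothing stereochemical has to be set; the one centre met on the way (C2 of the furanone and coumaranone intermediates) is racemic and vanishes when the furan becomes aromatic. Fragile features are the aldehyde, flanked by the 4-OH and 2'-OH groups (hemiacetal formation, reduction, oxidation), the tertiary alcohol, which ionises in acid and can close a chroman onto the 4-OH, and two very electron-rich arenes. The real difficulty is the regiochemistry of ring A, where three different oxygens (OH, OMe, ring O) alternate with three different carbon substituents (acyl carbon on C3a, chain, H), together with the crowded C3 position between the aryl group and the 4-OH. The key step exploits that the C3a–C7a bond of ring A can be the enone C=C of a furan-3(2H)-one whose C3 carbonyl lies next to C4. A 1,3-dioxygenated ketene-acetal diene that bonds through its acetal carbon to C3a then delivers 4-OH, the C5 chain, 6-OMe and 7-H at once, and the same C3 carbonyl later becomes the handle for the formyl carbon.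

## Logic of the disconnections

25 ⇒ 24 ⇒ 23. The two benzyl O–CH2 bonds of ring B are cut, then the two O–Si bonds (4-O and the tertiary O of the chain). The phenols and the tertiary alcohol cannot be carried free through enolate and palladium chemistry, so they stay masked to the end. This turns a polyphenolic aldehyde into a lipophilic, fully protected one. The forward steps must be neutral: buffered fluoride, and a hydrogenolysis that spares the aldehyde.

23 ⇒ 22 ⇒ 21 ⇒ 20. The C3–CHO bond is cut to the enol triflate 22, the triflate O–S bond to ketone 21, and the 4-O–Si bond to 20. The formyl carbon is the most sensitive carbon and is best added last as carbon monoxide; the oxygen it replaces is exactly the carbonyl that the ring A synthesis needs. The aldehyde problem becomes a ketone problem. The forward steps demand O-selective trapping of the C2 enolate, a carbonylation that outruns simple reduction at a hindered position, and prior capping of the chelated 4-OH.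

20 ⇒ 7 + 17. Ring A is cut at C7–C7a and C3a–C4. This removes the whole phloroglucinol problem at once: C4 to C7 with OH, chain, OMe and H come from 7; C3a and C7a with the furan oxygen and the C3 carbonyl come from 17. Two fragments of similar size result, each four or five steps from purchasable material. The forward step needs full regiocontrol (CH2 terminus to C7a, acetal carbon to C3a), enough reactivity from a push–pull enone, and loss of HBr and MeOSiMe3 without opening the furanone.

17 ⇒ 16 ⇒ 13 + 14. The C4–Br bond is cut, then the O1–C5 and C4–C5 bonds of the furanone, so that C5 comes from 14 and the rest from 13. Bromine serves only as leaving group for the aromatisation and as regiochemical marker, and is best put on the finished vinylogous ester. The heterocycle is reduced to an acyclic α-hydroxy methyl ketone. Forward, bromination must choose C4 over the dialkoxyphenyl ring and over C2, and the condensation must not isomerise the acyloin.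

13 ⇒ 9 + 10 ⇒ 8. The bond between the carbinol carbon and the acetyl carbon is cut, giving 9 and an acetyl anion equivalent from 10 (through 11 and 12); the two O–benzyl bonds of 9 lead to 8. This is the shortest way from a purchasable aldehyde to the acyloin. Forward, hydrolysis of the enol ether in 12 must be faster than ionisation of the electron-rich benzylic alcohol.

7 ⇒ 6 ⇒ 5 ⇒ 3 + 4; 3 ⇒ 2 ⇒ 1. The ketene acetal O–Si bond, then the enol O–CH3 bond, then the C–C bond between the acetoacetate α-carbon and the chain are cut; 3 goes back to 1 by O–Si and C–I cuts. The diene reduces to an alkylated acetoacetate, and the chain to a C5 diol that already holds the tertiary carbinol. The forward demands are O- rather than C-methylation under non-acidic conditions (the silyl ether would not survive the acid route, and the free alcohol would cyclise onto the ketone), γ-deprotonation in step 5, and monoalkylation in step 3.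

## Other disconnections considered

Alternative 1: The cut is in the furan ring, at O1–C2 and at the exocyclic C3–CH2 bond, leading back to the diarylalkyne A2 with two methoxymethyl ethers ortho to the alkyne. Forward, PtCl2 with 1,5-cyclooctadiene activates the alkyne, one acetal oxygen attacks C2, and its CH2OMe group migrates to C3 to give A1.
- In favour: carboalkoxylation of ortho-alkynylaryl acetals is an established reaction type. The two equivalent acetals remove any regiochemical question in ring A. The future formyl carbon arrives in the same step.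
- Against: A1 still lacks the C5 chain. It would have to be added by metalation between OCH2OMe and OMe, in competition with C7 and the benzylic CH2OMe. The CH2OMe group needs oxidation to the aldehyde, and the last acetal must be removed with acid next to a tertiary alcohol.
- Comparison: in structure it keeps ring A as a bought arene and forms the furan, the reverse of the chosen plan, which sets all four ring A substituents in one step. In mechanism Alternative 1 is the better plan, because its key step has close precedent and the chosen annulation has none. In step economy the two are about equal.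

Alternative 2: Ring A is cut at C6–C7 and C4–C5, leading to the furan diester A4 (2-aryl, 5-methyl, 3,4-diester) and the lactone A5. Forward, excess LiN(i-Pr)2 should deprotonate the furan methyl group, acylate it with A5, and close the ring by attack of the new ketone α-carbanion on the neighbouring ester, giving A3.
- In favour: ring A, the chain and its free tertiary alcohol come in one operation without a protecting group on the chain, and the C3 carbon is already present as an ester. On these two points it is the better plan.
- Against: A5 has its own acidic α-hydrogens and A4 can self-condense, so the order of deprotonations is hard to control. A3 has two free phenols, so the 6-OH must be methylated selectively (chelation of the 4-OH helps). The ester needs reduction and re-oxidation to the aldehyde.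
- Comparison: structurally both plans build ring A on a preformed 2-aryl furan unit and are equally convergent. Mechanistically both rest on an unproven annulation, so neither has the advantage, though the chosen plan fixes the OH/OMe difference in the diene instead of by a later selective methylation. Step counts are similar.

Alternative 3: The cut is C3–C3a, which traces the benzofuran-3-carboxylate to the flavanone A7, where ring A is still bonded to the carbonyl carbon. Forward, PhI(OAc)2 and acid in trimethyl orthoformate and methanol activate C3 of the enol ether of A7; ring A migrates from C4 to C3 and the pyranone contracts to the trans dihydrobenzofuran ester A6.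
- In favour: oxidative ring contraction of flavanones is known chemistry. Ring A would come from a symmetrical aryl ketone, so its pattern is not in question. The lactone later delivers both the 4-OH and, with a methyl Grignard reagent, the tertiary alcohol, an elegant point on which it is better.
- Against: with a 2,4-dialkoxyphenyl group on C2, the competing shift of ring B (isoflavone formation) and oxidation of the electron-rich rings are likely. After the key step the plan still needs dehydrogenation to the benzofuran, chemoselective methyl addition to the lactone beside the ester, and ester-to-aldehyde adjustment. Two stereocentres are made only to be destroyed.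
- Comparison: on precedent for the key step the alternative is better. On structure it is linear where the chosen plan is convergent. On step count it is clearly longer.

Key step: step 10

Remark: all sp3 stereocentres met on the way (in 5, 12, 13 and 15–21) are racemic or mixed and are written without configuration, so a racemate is not drawn as a single enantiomer; each is erased before the target. Compounds 6 and 7 are drawn as one geometric isomer each, although mixtures are expected and converge.

## Steps

Step 1
Reactants: 1 3-methylbutane-1,3-diol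
Product: 2 4-iodo-2-methylbutan-2-ol
Conditions: I2, PPh3, imidazole, CH2Cl2, 0 °C → rt
Reagents that add atoms: iodine, II
Why: Appel iodination; the primary hydroxyl forms the alkoxyphosphonium ion and is displaced far faster than the hindered tertiary hydroxyl, and without base the iodo alcohol does not close to an oxetane.

Step 2
Reactants: 2 4-iodo-2-methylbutan-2-ol
Product: 3 triethyl[(4-iodo-2-methylbutan-2-yl)oxy]silane
Conditions: Et3SiOTf, 2,6-lutidine, CH2Cl2, −78 → 0 °C
Reagents that add atoms: triethylsilyl trifluoromethanesulfonate, CC[Si](CC)(CC)OS(=O)(=O)C(F)(F)F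
Why: Silyl triflate silylation of a tertiary alcohol; the triethylsilyl ether withstands enolates, amide bases and palladium, leaves with fluoride at the end, and keeps the hydroxyl from cyclising onto the ketone of 5.

Step 3
Reactants: 4 methyl acetoacetate; 3 triethyl[(4-iodo-2-methylbutan-2-yl)oxy]silane
Product: 5 methyl 2-acetyl-5-methyl-5-(triethylsilyloxy)hexanoate (racemic)
Conditions: 4 (1.5 equiv), NaH, THF/DMF, 0 °C; then 3, 55 °C
Reagents that add atoms: none
Why: Acetoacetic ester alkylation (SN2 of the sodium enolate on an unhindered primary iodide); excess 4 limits dialkylation, and the new stereocentre is racemic and disappears in step 4.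

Step 4
Reactants: 5 methyl 2-acetyl-5-methyl-5-(triethylsilyloxy)hexanoate
Product: 6 methyl (E)-3-methoxy-2-[3-methyl-3-(triethylsilyloxy)butyl]but-2-enoate
Conditions: KOt-Bu, DMPU/THF, 0 °C; Me2SO4, 0 °C → rt
Reagents that add atoms: dimethyl sulfate, COS(=O)(=O)OC
Why: O-alkylation of a β-keto ester enolate; the dissociated potassium enolate in a dipolar aprotic medium meets the hard sulfate at oxygen, while C-methylation would have to build a quaternary centre. Basic conditions spare the silyl ether, which the usual orthoformate and acid method would not, and either enol ether geometry serves in step 5.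

Step 5
Reactants: 6 methyl (E)-3-methoxy-2-[3-methyl-3-(triethylsilyloxy)butyl]but-2-enoate
Product: 7 (1Z)-1,3-dimethoxy-2-(3-methyl-3-triethylsilyloxybutyl)-1-trimethylsilyloxybuta-1,3-diene
Conditions: LiN(i-Pr)2 (commercial solution), THF, −78 °C; Me3SiCl, −78 → 0 °C; pentane filtration, used crude
Reagents that add atoms: chlorotrimethylsilane, C[Si](C)(C)Cl
Why: γ-Deprotonation of the β-methoxy enoate to the extended enolate and O-silylation, the standard preparation of Brassard-type dienes; the methyl group is the only site whose anion is conjugated to the ester.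

Step 6
Reactants: 8 2,4-dihydroxybenzaldehyde
Product: 9 2,4-bis(benzyloxy)benzaldehyde
Conditions: BnBr, K2CO3, DMF, 60 °C
Reagents that add atoms: benzyl bromide, BrCc1ccccc1
Why: Williamson etherification of both phenols; benzyl ethers survive organolithium, amide acetal, bromination, the annulation, KN(SiMe3)2 and palladium carbonylation.

Step 7
Reactants: 9 2,4-bis(benzyloxy)benzaldehyde; 10 ethyl vinyl ether
Product: 13 1-[2,4-bis(benzyloxy)phenyl]-1-hydroxypropan-2-one (racemic), via 1-ethoxyvinyllithium 11 (not isolated), via enol ether adduct 12 (not isolated)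
Conditions: 10 (excess), t-BuLi, THF, −78 → 0 °C; 9, −78 °C; then 0.5 M HCl (aq), THF, 0 °C
Reagents that add atoms: water, O
Why: A metallated enol ether acts as acetyl anion equivalent and adds 1,2 to the aldehyde; the 2-ethoxyallyl alcohol hydrolyses in cold dilute acid within minutes, faster than the electron-rich benzylic alcohol can ionise. The carbinol centre is racemic.

Step 8
Reactants: 13 1-[2,4-bis(benzyloxy)phenyl]-1-hydroxypropan-2-one; 14 N,N-dimethylformamide dimethyl acetal
Product: 16 2-[2,4-bis(benzyloxy)phenyl]furan-3(2H)-one (racemic), via enaminone 15 (not isolated)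
Conditions: 14 (3 equiv), PhMe, 80 °C; evaporate; 1 M H2SO4 (aq), THF, rt
Reagents that add atoms: none
Why: Enaminone formation at the methyl ketone, then acid-promoted addition of the hydroxyl to the iminium carbon and loss of dimethylamine, the standard route from α-hydroxy ketones to 3(2H)-furanones. During heating the hydroxyl is tied up by exchange with the amide acetal, which limits enediol isomerisation.

Step 9
Reactants: 16 2-[2,4-bis(benzyloxy)phenyl]furan-3(2H)-one
Product: 17 2-[2,4-bis(benzyloxy)phenyl]-4-bromofuran-3(2H)-one (racemic)
Conditions: NBS (1.0 equiv), CH2Cl2, −20 → 0 °C, dark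
Reagents that add atoms: N-bromosuccinimide, O=C1CCC(=O)N1Br
Why: Electrophilic bromination at the nucleophilic α-carbon of the vinylogous ester (addition to the enol ether, loss of H-4), an established halogenation of 3(2H)-furanones; low temperature, one equivalent and a non-polar solvent favour C4 over the dialkoxyphenyl ring and C2.

Step 10
Reactants: 7 (1Z)-1,3-dimethoxy-2-(3-methyl-3-triethylsilyloxybutyl)-1-trimethylsilyloxybuta-1,3-diene; 17 2-[2,4-bis(benzyloxy)phenyl]-4-bromofuran-3(2H)-one
Product: 20 2-[2,4-bis(benzyloxy)phenyl]-4-hydroxy-6-methoxy-5-(3-methyl-3-triethylsilyloxybutyl)benzofuran-3(2H)-one (racemic), via cycloadduct 18 (not isolated), via dienone 19 (not isolated)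
Conditions: 7 (2.5 equiv), PhMe, 90 °C, Ar; then Et3N, 0 °C → rt; aq. NH4Cl
Reagents that add atoms: none
Why: Proposed new method: the electron-rich CH2 terminus of 7 bonds to C5 of 17 (the β-carbon of the vinylogous ester) and the acetal carbon bonds to the brominated α-carbon in a concerted, asynchronous [4+2] addition; the closest known reaction is the regiospecific resorcinol annulation of ketene-acetal dienes with 2-haloquinones and α-halo enones. Ring A closes as the six-membered carbocycle of the cis-fused cycloadduct 18 by the two new bonds C7–C7a and C3a–C4; if the process is stepwise, the second bond forms by 6-exo-trig Claisen-type attack of the bromo enolate on the ester and the connectivity is the same. Unlike a quinone adduct, 18 has no acidic hydrogen at the ring fusion, so HBr should leave through the C2 enol, whose allylic C3a–Br bond ionises with help from O1 and the aryl group before H-7a is taken by Et3N. Expulsion of MeOSiMe3 from the mixed acetal gives dienone 19, which tautomerises to the chelated phenol 20. Regiochemistry is the only selectivity needed, and it is secured by the polarity match and by bromine, which ends on the carbon that becomes C3a and so puts OH on C4, the chain on C5, OMe on C6 and H on C7. The stereocentres of 18 are transient, and C2 stays racemic, which does not matter because it becomes sp2 in step 12. Heat is chosen over a Lewis acid because silyl triflates or metal halides would turn the C2–H acidic furanone into its 3-silyloxyfuran or open it by retro-oxa-Michael reaction after a stepwise addition.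

Step 11
Reactants: 20 2-[2,4-bis(benzyloxy)phenyl]-4-hydroxy-6-methoxy-5-(3-methyl-3-triethylsilyloxybutyl)benzofuran-3(2H)-one
Product: 21 2-[2,4-bis(benzyloxy)phenyl]-4-(tert-butyldimethylsilyloxy)-6-methoxy-5-(3-methyl-3-triethylsilyloxybutyl)benzofuran-3(2H)-one (racemic)
Conditions: t-BuMe2SiCl, imidazole, DMAP (cat.), DMF, 40 °C, Ar
Reagents that add atoms: tert-butyldimethylsilyl chloride, CC(C)(C)[Si](C)(C)Cl
Why: Phenol silylation; the chelated, flanked 4-OH is slow, hence DMAP and gentle warming, while imidazole is too weak to silylate the ketone enol. Air is excluded because 2-aryl coumaranones autoxidise at C2.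

Step 12
Reactants: 21 2-[2,4-bis(benzyloxy)phenyl]-4-(tert-butyldimethylsilyloxy)-6-methoxy-5-(3-methyl-3-triethylsilyloxybutyl)benzofuran-3(2H)-one
Product: 22 2-[2,4-bis(benzyloxy)phenyl]-4-(tert-butyldimethylsilyloxy)-6-methoxy-5-(3-methyl-3-triethylsilyloxybutyl)benzofuran-3-yl trifluoromethanesulfonate
Conditions: KN(SiMe3)2, THF, −78 °C; PhNTf2, −78 → 0 °C
Reagents that add atoms: N-phenylbis(trifluoromethanesulfonimide), O=S(=O)(N(c1ccccc1)S(=O)(=O)C(F)(F)F)C(F)(F)F
Why: Enol triflate formation; deprotonation of the doubly activated C2–H gives the aromatic 3-oxidobenzofuran, which is trapped on oxygen. This erases the C2 stereocentre and turns the activating carbonyl into a coupling handle.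

Step 13
Reactants: 22 2-[2,4-bis(benzyloxy)phenyl]-4-(tert-butyldimethylsilyloxy)-6-methoxy-5-(3-methyl-3-triethylsilyloxybutyl)benzofuran-3-yl trifluoromethanesulfonate
Product: 23 2-[2,4-bis(benzyloxy)phenyl]-4-(tert-butyldimethylsilyloxy)-6-methoxy-5-(3-methyl-3-triethylsilyloxybutyl)benzofuran-3-carbaldehyde
Conditions: Pd(OAc)2 (10 mol%), dppp (10 mol%), CO (1 atm), Et3SiH, Et3N, DMF, 70 °C
Reagents that add atoms: carbon monoxide, [C-]#[O+]
Why: Palladium-catalysed reductive carbonylation of an enol triflate: oxidative addition to zerovalent palladium, CO insertion to the acylpalladium species, and hydride transfer from the silane; the chelating diphosphine favours CO insertion over direct reduction. Loss of the aryl silyl ether here would be harmless.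

Step 14
Reactants: 23 2-[2,4-bis(benzyloxy)phenyl]-4-(tert-butyldimethylsilyloxy)-6-methoxy-5-(3-methyl-3-triethylsilyloxybutyl)benzofuran-3-carbaldehyde
Product: 24 2-[2,4-bis(benzyloxy)phenyl]-4-hydroxy-5-(3-hydroxy-3-methylbutyl)-6-methoxybenzofuran-3-carbaldehyde
Conditions: Bu4NF, AcOH, THF, 0 → 40 °C
Reagents that add atoms: none
Why: Fluoride cleavage of the aryl silyl ether and the tertiary triethylsilyl ether; acetic acid buffers the phenoxide beside the aldehyde, and the absence of strong acid avoids ionisation of the tertiary alcohol and chroman formation.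

Step 15
Reactants: 24 2-[2,4-bis(benzyloxy)phenyl]-4-hydroxy-5-(3-hydroxy-3-methylbutyl)-6-methoxybenzofuran-3-carbaldehyde
Product: 25 2-(2,4-dihydroxyphenyl)-4-hydroxy-5-(3-hydroxy-3-methylbutyl)-6-methoxybenzofuran-3-carbaldehyde
Conditions: H2 (1 atm), 10% Pd/C, EtOAc, rt, stopped when debenzylation is complete
Reagents that add atoms: none
Why: Hydrogenolysis of aryl benzyl ethers; the aldehyde is a chelated vinylogous formate and should be reduced far more slowly than the O–benzyl bonds, and the tetrasubstituted furan double bond is inert.

## Compound list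

1 | 3-methylbutane-1,3-diol | CC(C)(O)CCO | starting material
2 | 4-iodo-2-methylbutan-2-ol | CC(C)(O)CCI | intermediate
3 | triethyl[(4-iodo-2-methylbutan-2-yl)oxy]silane | CC[Si](CC)(CC)OC(C)(C)CCI | intermediate
4 | methyl acetoacetate | COC(=O)CC(C)=O | starting material
5 | methyl 2-acetyl-5-methyl-5-(triethylsilyloxy)hexanoate (racemic) | COC(=O)C(CCC(C)(C)O[Si](CC)(CC)CC)C(C)=O | intermediate
6 | methyl (E)-3-methoxy-2-[3-methyl-3-(triethylsilyloxy)butyl]but-2-enoate (E drawn, mixture expected) | CO/C(C)=C(/C(=O)OC)CCC(C)(C)O[Si](CC)(CC)CC | intermediate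
7 | (1Z)-1,3-dimethoxy-2-(3-methyl-3-triethylsilyloxybutyl)-1-trimethylsilyloxybuta-1,3-diene (either ketene acetal isomer serves) | C=C(OC)/C(CCC(C)(C)O[Si](CC)(CC)CC)=C(/OC)O[Si](C)(C)C | intermediate
8 | 2,4-dihydroxybenzaldehyde | O=Cc1ccc(O)cc1O | starting material
9 | 2,4-bis(benzyloxy)benzaldehyde | O=Cc1ccc(OCc2ccccc2)cc1OCc1ccccc1 | intermediate
10 | ethyl vinyl ether | C=COCC | starting material
11 | 1-ethoxyvinyllithium | [Li]C(=C)OCC | intermediate
12 | 1-[2,4-bis(benzyloxy)phenyl]-2-ethoxyprop-2-en-1-ol (racemic, formed as its lithium alkoxide) | C=C(OCC)C(O)c1ccc(OCc2ccccc2)cc1OCc1ccccc1 | intermediate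
13 | 1-[2,4-bis(benzyloxy)phenyl]-1-hydroxypropan-2-one (racemic) | CC(=O)C(O)c1ccc(OCc2ccccc2)cc1OCc1ccccc1 | intermediate
14 | N,N-dimethylformamide dimethyl acetal | COC(OC)N(C)C | starting material
15 | (E)-1-[2,4-bis(benzyloxy)phenyl]-4-(dimethylamino)-1-hydroxybut-3-en-2-one (racemic) | CN(C)/C=C/C(=O)C(O)c1ccc(OCc2ccccc2)cc1OCc1ccccc1 | intermediate
16 | 2-[2,4-bis(benzyloxy)phenyl]furan-3(2H)-one (racemic) | O=C1C=COC1c1ccc(OCc2ccccc2)cc1OCc1ccccc1 | intermediate
17 | 2-[2,4-bis(benzyloxy)phenyl]-4-bromofuran-3(2H)-one (racemic) | O=C1C(Br)=COC1c1ccc(OCc2ccccc2)cc1OCc1ccccc1 | intermediate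
18 | 2-[2,4-bis(benzyloxy)phenyl]-3a-bromo-4,6-dimethoxy-5-(3-methyl-3-triethylsilyloxybutyl)-4-trimethylsilyloxy-3a,4,7,7a-tetrahydrobenzofuran-3(2H)-one (cis-fused, mixture of diastereomers) | O=C1C(c2ccc(OCc3ccccc3)cc2OCc2ccccc2)OC2CC(OC)=C(CCC(C)(C)O[Si](CC)(CC)CC)C(OC)(O[Si](C)(C)C)C12Br | intermediate
19 | 2-[2,4-bis(benzyloxy)phenyl]-6-methoxy-5-(3-methyl-3-triethylsilyloxybutyl)benzofuran-3,4(2H,7H)-dione (racemic) | O=C1C(c2ccc(OCc3ccccc3)cc2OCc2ccccc2)OC2=C1C(=O)C(CCC(C)(C)O[Si](CC)(CC)CC)=C(OC)C2 | intermediate
20 | 2-[2,4-bis(benzyloxy)phenyl]-4-hydroxy-6-methoxy-5-(3-methyl-3-triethylsilyloxybutyl)benzofuran-3(2H)-one (racemic) | O=C1C(c2ccc(OCc3ccccc3)cc2OCc2ccccc2)Oc2cc(OC)c(CCC(C)(C)O[Si](CC)(CC)CC)c(O)c12 | intermediate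
21 | 2-[2,4-bis(benzyloxy)phenyl]-4-(tert-butyldimethylsilyloxy)-6-methoxy-5-(3-methyl-3-triethylsilyloxybutyl)benzofuran-3(2H)-one (racemic) | O=C1C(c2ccc(OCc3ccccc3)cc2OCc2ccccc2)Oc2cc(OC)c(CCC(C)(C)O[Si](CC)(CC)CC)c(O[Si](C)(C)C(C)(C)C)c12 | intermediate
22 | 2-[2,4-bis(benzyloxy)phenyl]-4-(tert-butyldimethylsilyloxy)-6-methoxy-5-(3-methyl-3-triethylsilyloxybutyl)benzofuran-3-yl trifluoromethanesulfonate | COc1cc2oc(-c3ccc(OCc4ccccc4)cc3OCc3ccccc3)c(OS(=O)(=O)C(F)(F)F)c2c(O[Si](C)(C)C(C)(C)C)c1CCC(C)(C)O[Si](CC)(CC)CC | intermediate
23 | 2-[2,4-bis(benzyloxy)phenyl]-4-(tert-butyldimethylsilyloxy)-6-methoxy-5-(3-methyl-3-triethylsilyloxybutyl)benzofuran-3-carbaldehyde | COc1cc2oc(-c3ccc(OCc4ccccc4)cc3OCc3ccccc3)c(C=O)c2c(O[Si](C)(C)C(C)(C)C)c1CCC(C)(C)O[Si](CC)(CC)CC | intermediate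
24 | 2-[2,4-bis(benzyloxy)phenyl]-4-hydroxy-5-(3-hydroxy-3-methylbutyl)-6-methoxybenzofuran-3-carbaldehyde | COc1cc2oc(-c3ccc(OCc4ccccc4)cc3OCc3ccccc3)c(C=O)c2c(O)c1CCC(C)(C)O | intermediate
25 | 2-(2,4-dihydroxyphenyl)-4-hydroxy-5-(3-hydroxy-3-methylbutyl)-6-methoxybenzofuran-3-carbaldehyde | COc1cc2oc(-c3ccc(O)cc3O)c(C=O)c2c(O)c1CCC(C)(C)O | target

## Step count and least certain steps

Total: 15 steps. Longest linear sequence: 11 steps (steps 1–5 and 10–15, from 1 to 25); the dienophile branch (steps 6–9) joins at step 10.

Step 10 (key step, new method). Three things may go wrong: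
- The push–pull dienophile may react too slowly, so that the diene decomposes thermally first.
- A stepwise addition may be followed by retro-oxa-Michael opening of the furanone, or silyl transfer may aromatise the enolisable furanone to an unreactive silyloxyfuran.
- HBr loss may stall because the ring-fusion hydrogen is not acidic.

Fallback with known chemistry, setting out from 8 and 3 and returning at 25:
- 8 is silylated (i-Pr3SiCl, imidazole, DMF) to 2,4-bis(triisopropylsilyloxy)benzaldehyde F1, which lithiated trimethylsilyldiazomethane (Colvin homologation) converts into 1-ethynyl-2,4-bis(triisopropylsilyloxy)benzene F2.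
- Commercial 5-methoxyresorcinol gives 1-methoxy-3,5-bis(methoxymethoxy)benzene F3 (MeOCH2Cl, i-Pr2NEt). Lithiation between the two acetal oxygens (n-BuLi) and iodine quench give 2-iodo-5-methoxy-1,3-bis(methoxymethoxy)benzene F4.
- Sonogashira coupling of F2 with F4 (PdCl2(PPh3)2, CuI, Et3N) gives the diarylalkyne F5. PtCl2 with 1,5-cyclooctadiene in toluene closes the furan with transfer of CH2OMe to C3, giving the 3-(methoxymethyl)benzofuran F6 (the same structure as A1).
- Lithiation at C5 between OCH2OMe and OMe (n-BuLi, THF, 0 °C) and alkylation with 3 give the 5-alkylbenzofuran F7. DDQ in wet CH2Cl2 oxidises CH2OMe to the aldehyde F8.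
- Bu4NF removes the three silyl groups to give the methoxymethyl-protected aldehyde F9, and dilute HCl in THF/MeOH at room temperature cleaves the chelated acetal to 25.

Step 8. Base-promoted enediol isomerisation of the secondary benzylic acyloin to the conjugated aryl ketone may compete with enaminone formation during heating. Fallback, from 9 and 10 (through 11) back to 16: the lithium alkoxide is trapped with Et3SiCl before work-up and only the enol ether is hydrolysed (oxalic acid on wet silica), giving the O-silyl acyloin F10, which cannot enolise towards the carbinol carbon. Condensation with 14 followed by 1 M HCl in THF (desilylation and cyclisation) gives 16.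

Step 9. Bromination may go to the dialkoxyphenyl ring or to C2 instead of C4. Fallback, from 15 (isolated by evaporation after the first stage of step 8) back to 17: the far more nucleophilic enaminone is brominated first (NBS, CH2Cl2, −78 °C) to the α-bromo enaminone F11, which is cyclised with 1 M H2SO4 in THF to 17.

Step 13. Premature hydride transfer (reduction of the triflate to C3–H) or slow oxidative addition at the hindered position may defeat the formylation. Fallback, from 22 back to 23: Stille coupling with tributyl(vinyl)stannane (Pd(PPh3)4, LiCl, THF, 65 °C), which has no hydride source, gives the 3-vinylbenzofuran F12. Lemieux–Johnson cleavage (OsO4 cat., NaIO4, 2,6-lutidine, dioxane/water) gives 23.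

Step 15. Over-reduction of the aldehyde may accompany debenzylation. Fallback, from 23 back to 25: the benzyl ethers are cleaved without hydrogen by BCl3 and pentamethylbenzene in CH2Cl2 at −78 °C while the silyl ethers still mask the tertiary alcohol and the 4-OH, giving the bis-silyl triol aldehyde F13. Bu4NF/AcOH then gives 25.

## Further compounds

F1 | step 10 | 2,4-bis(triisopropylsilyloxy)benzaldehyde | O=Cc1ccc(O[Si](C(C)C)(C(C)C)C(C)C)cc1O[Si](C(C)C)(C(C)C)C(C)C
F2 | step 10 | 1-ethynyl-2,4-bis(triisopropylsilyloxy)benzene | C#Cc1ccc(O[Si](C(C)C)(C(C)C)C(C)C)cc1O[Si](C(C)C)(C(C)C)C(C)C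
F3 | step 10 | 1-methoxy-3,5-bis(methoxymethoxy)benzene | COCOc1cc(OC)cc(OCOC)c1
F4 | step 10 | 2-iodo-5-methoxy-1,3-bis(methoxymethoxy)benzene | COCOc1cc(OC)cc(OCOC)c1I
F5 | step 10 | 1-{[4-methoxy-2,6-bis(methoxymethoxy)phenyl]ethynyl}-2,4-bis(triisopropylsilyloxy)benzene | COCOc1cc(OC)cc(OCOC)c1C#Cc1ccc(O[Si](C(C)C)(C(C)C)C(C)C)cc1O[Si](C(C)C)(C(C)C)C(C)C
F6 | step 10 | 2-[2,4-bis(triisopropylsilyloxy)phenyl]-6-methoxy-4-(methoxymethoxy)-3-(methoxymethyl)benzofuran | COCc1c(-c2ccc(O[Si](C(C)C)(C(C)C)C(C)C)cc2O[Si](C(C)C)(C(C)C)C(C)C)oc2cc(OC)cc(OCOC)c12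
F7 | step 10 | 2-[2,4-bis(triisopropylsilyloxy)phenyl]-6-methoxy-4-(methoxymethoxy)-3-(methoxymethyl)-5-(3-methyl-3-triethylsilyloxybutyl)benzofuran | COCc1c(-c2ccc(O[Si](C(C)C)(C(C)C)C(C)C)cc2O[Si](C(C)C)(C(C)C)C(C)C)oc2cc(OC)c(CCC(C)(C)O[Si](CC)(CC)CC)c(OCOC)c12
F8 | step 10 | 2-[2,4-bis(triisopropylsilyloxy)phenyl]-6-methoxy-4-(methoxymethoxy)-5-(3-methyl-3-triethylsilyloxybutyl)benzofuran-3-carbaldehyde | O=Cc1c(-c2ccc(O[Si](C(C)C)(C(C)C)C(C)C)cc2O[Si](C(C)C)(C(C)C)C(C)C)oc2cc(OC)c(CCC(C)(C)O[Si](CC)(CC)CC)c(OCOC)c12
F9 | step 10 | 2-(2,4-dihydroxyphenyl)-5-(3-hydroxy-3-methylbutyl)-6-methoxy-4-(methoxymethoxy)benzofuran-3-carbaldehyde | O=Cc1c(-c2ccc(O)cc2O)oc2cc(OC)c(CCC(C)(C)O)c(OCOC)c12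
F10 | step 8 | 1-[2,4-bis(benzyloxy)phenyl]-1-(triethylsilyloxy)propan-2-one (racemic) | CC(=O)C(O[Si](CC)(CC)CC)c1ccc(OCc2ccccc2)cc1OCc1ccccc1
F11 | step 9 | (Z)-1-[2,4-bis(benzyloxy)phenyl]-3-bromo-4-(dimethylamino)-1-hydroxybut-3-en-2-one (racemic) | CN(C)/C=C(\Br)C(=O)C(O)c1ccc(OCc2ccccc2)cc1OCc1ccccc1
F12 | step 13 | 2-[2,4-bis(benzyloxy)phenyl]-4-(tert-butyldimethylsilyloxy)-6-methoxy-5-(3-methyl-3-triethylsilyloxybutyl)-3-vinylbenzofuran | C=Cc1c(-c2ccc(OCc3ccccc3)cc2OCc2ccccc2)oc2cc(OC)c(CCC(C)(C)O[Si](CC)(CC)CC)c(O[Si](C)(C)C(C)(C)C)c12
F13 | step 15 | 4-(tert-butyldimethylsilyloxy)-2-(2,4-dihydroxyphenyl)-6-methoxy-5-(3-methyl-3-triethylsilyloxybutyl)benzofuran-3-carbaldehyde | O=Cc1c(-c2ccc(O)cc2O)oc2cc(OC)c(CCC(C)(C)O[Si](CC)(CC)CC)c(O[Si](C)(C)C(C)(C)C)c12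
A1 | alternative 1 | 2-[2,4-bis(triisopropylsilyloxy)phenyl]-6-methoxy-4-(methoxymethoxy)-3-(methoxymethyl)benzofuran | COCc1c(-c2ccc(O[Si](C(C)C)(C(C)C)C(C)C)cc2O[Si](C(C)C)(C(C)C)C(C)C)oc2cc(OC)cc(OCOC)c12
A2 | alternative 1 | 1-{[4-methoxy-2,6-bis(methoxymethoxy)phenyl]ethynyl}-2,4-bis(triisopropylsilyloxy)benzene | COCOc1cc(OC)cc(OCOC)c1C#Cc1ccc(O[Si](C(C)C)(C(C)C)C(C)C)cc1O[Si](C(C)C)(C(C)C)C(C)C
A3 | alternative 2 | methyl 2-[2,4-bis(benzyloxy)phenyl]-4,6-dihydroxy-5-(3-hydroxy-3-methylbutyl)benzofuran-3-carboxylate | COC(=O)c1c(-c2ccc(OCc3ccccc3)cc2OCc2ccccc2)oc2cc(O)c(CCC(C)(C)O)c(O)c12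
A4 | alternative 2 | dimethyl 2-[2,4-bis(benzyloxy)phenyl]-5-methylfuran-3,4-dicarboxylate | COC(=O)c1c(C)oc(-c2ccc(OCc3ccccc3)cc2OCc2ccccc2)c1C(=O)OC
A5 | alternative 2 | 6,6-dimethyltetrahydro-2H-pyran-2-one | CC1(C)CCCC(=O)O1
A6 | alternative 3 | racemic methyl trans-2-[2,4-bis(benzyloxy)phenyl]-6-methoxy-2,3-dihydrobenzofuran-3-carboxylate with a dihydropyran-2-one fused across C4 (O) and C5 (CH2CH2C=O), one enantiomer drawn | COC(=O)[C@@H]1[C@@H](c2ccc(OCc3ccccc3)cc2OCc2ccccc2)Oc2cc(OC)c3CCC(=O)Oc3c21
A7 | alternative 3 | racemic 2-[2,4-bis(benzyloxy)phenyl]-7-methoxychroman-4-one with a dihydropyran-2-one fused across C5 (O) and C6 (CH2CH2C=O) | O=C1CC(c2ccc(OCc3ccccc3)cc2OCc2ccccc2)Oc2cc(OC)c3CCC(=O)Oc3c21
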